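The data stem from a simulated flask from invented constants, noise included.

X, with any D counted in, is the product I want from this flask, and the doubt is whether solid forms.

| flask | J | remark | time |
|---|---|---|---|
| Wednesday's | 0.041 M | run made earlier |  |
| Monday's | 0.091 M | run made earlier |  |
| flask | 0.061 M |  | 4.0 min |

- Wednesday's (time / min: X / %, D / %): 0.200: 3, 0; 0.667: 7, 0; 1.00: 12, 3; 1.50: 14, 0; 2.50: 22, 0; 3.00: 25, 0; 4.00: 32, 0
- Monday's (time / min: X / %, D / %): 0.200: 0, 0; 0.667: 9, 0; 1.00: 12, 0; 1.50: 13, 0; 2.50: 20, 2; 3.00: 22, 0; 4.00: 27, 0

(each reading ± 1.5 percentage points)

- X is meant together with its D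
- solid, in amounts per volume of the solution: D

* the X and D together standing at 4.0 min, as a percentage of the J charged
* concentration of X in solution at 4.0 min, in percent of saturation

The lone D readings of 3% and 2% sit among zeros, so I read them as scatter. But I still need a measure that carries across time and charge. I take the apparent first-order constant, which I call the fill constant k: the natural logarithm of one over the share not yet X or D, divided by the time. The last single readings give 0.0964 min⁻¹ on Wednesday and 0.0787 min⁻¹ on Monday. The flask's 0.061 M lies at their geometric middle, 0.0611 M, so I take the flask's k as their mean, 0.0875 min⁻¹. That gives 29.5%, or 0.0180 M of X. Going round once more, this is less than the 0.0246 M of Monday's last reading, which showed no crystals. So, barring supersaturation, I expect none in the flask, and I estimate it below 73.2% of saturation, a ceiling read from that one scattered reading.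

The forecast gives 30% and 50%, the second “only loosely constrained”, where I give 29.5% and a ceiling.

The flask gives 29.2% and 52.3%, with D at 0%.

    D ⇌ X, rate k1*(cs1 - [X]) while solid is left; crystals form when [X] > cs1 (solubility = 34.0 mM, k = 0.0396 s⁻¹)
    2 J → G (k = 0.0130 M⁻¹ s⁻¹)
    J → X (k = 0.00170 s⁻¹)

At 4.0 min the flask's k gives 29.5% against the 29.2% the flask holds, and the flask's share not yet X is J at 50.7% plus G at 20.2%, each G counted as the two J it holds. The neighbouring flask, the same charge read at 2.5 min, gets 19.6% from k, and it stands at 20.4%.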